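**Plan**

- Retrosynthetic cuts: the C15–O ester bond (releasing the C30 ω‑hydroxy acid), C13=C14, the C9–C11 bond, C7–C8 of ring B, and last the two ring‑A bonds C1–C10 and C4–C5.
- Enabling feature (labdane numbering): in ring A the quaternary C10 (CH3, C9) and its neighbour C5 (H, C6) are trans, and the C3 oxygen sits 1,4 to C10. This is the pattern a 1‑amino‑3‑siloxybutadiene and an (E)‑2‑methyl‑2‑enal give in a [4+2] addition.
- Forward: ring A by enantioselective Diels–Alder (steps 1–5); C4 gem‑dimethyl and ring B by intramolecular aldol condensation (steps 6–11); C9 side chain and the C7–C8 alkene (steps 12–17); C13–C15 (steps 18–20); C30 acid (steps 21–24); ester and desilylation (steps 25–26).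
- Stereochemistry: C5/C10 absolute from the chiral cobalt–salen catalyst, relative from the E enal; C3 from axial hydride delivery; C9 from axial protonation in the Li/NH3 reduction; C13=C14 E from the phosphonate olefination.

Key step: step 5

Assumption: the (S,S) ligand (and, in the fallback, the (2R,5R) auxiliary) is taken as the enantiomer that leaves open the enal face leading to the (5R,6S) adduct 9; if a first correlation shows the opposite sense, the mirror‑image ligand is used with nothing else changed.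

**Route**

Step 1
Reactants: 1 3‑(benzyloxy)propanal; 2 2‑(triphenylphosphoranylidene)propanal
Product: 3 (E)‑5‑(benzyloxy)‑2‑methylpent‑2‑enal
Conditions: toluene, 90 °C
Reagents that add atoms: none
Why: Wittig olefination with the formyl‑stabilised ylide is under thermodynamic control and should give the trisubstituted (E)‑enal, with the formyl group trans to the new β‑substituent.

Step 2
Reactants: 4 (E)‑4‑methoxybut‑3‑en‑2‑one; 5 benzylamine
Product: 6 (Z)‑4‑(benzylamino)but‑3‑en‑2‑one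
Conditions: CH2Cl2, 0 °C → rt
Reagents that add atoms: none
Why: Conjugate addition–elimination (amine exchange on a vinylogous ester) replaces methoxide by the amine and is driven by the hydrogen‑bonded vinylogous amide.

Step 3
Reactants: 6 vinylogous amide
Product: 7 methyl benzyl[(1E)‑3‑oxobut‑1‑en‑1‑yl]carbamate
Conditions: NaN(SiMe3)2, THF, −78 °C; ClCO2Me, −78 → 0 °C
Reagents that add atoms: methyl chloroformate, COC(=O)Cl
Why: N‑Acylation of the sodium salt of the vinylogous amide gives the vinylogous imide, whose alkene settles in the E form once the N–H hydrogen bond is gone.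

Step 4
Reactants: 7 vinylogous imide
Product: 8 methyl benzyl{(1E)‑3‑[(tert‑butyldimethylsilyl)oxy]buta‑1,3‑dien‑1‑yl}carbamate
Conditions: KN(SiMe3)2, THF, −78 °C; TBSCl, −78 °C → rt
Reagents that add atoms: tert‑butyldimethylsilyl chloride, CC(C)(C)[Si](C)(C)Cl
Why: Kinetic deprotonation of the methyl ketone and O‑silylation of the potassium enolate (silyl enol ether formation) should give the 1‑carbamato‑3‑siloxydiene with the carbamate untouched.

Step 5
Reactants: 3 (E)‑enal; 8 carbamato siloxydiene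
Product: 9 methyl benzyl{(5R,6S)‑5‑[2‑(benzyloxy)ethyl]‑3‑[(tert‑butyldimethylsilyl)oxy]‑6‑formyl‑6‑methylcyclohex‑2‑en‑1‑yl}carbamate (C1 epimers)
Conditions: (S,S)‑(salen)Co(SbF6) (5 mol%; salen = N,N′‑bis(3,5‑di‑tert‑butylsalicylidene)cyclohexane‑1,2‑diaminate; trivalent cobalt), 4 Å MS, CH2Cl2, −20 °C → rt
Reagents that add atoms: none
Why: The cationic cobalt–salen complex binds the formyl oxygen of 3 and lowers its LUMO, and the polarised diene 8 adds in a concerted, asynchronous [4+2] cycloaddition in which its CH2 terminus bonds to the enal β‑carbon (C4–C5) and its nitrogen‑bearing terminus to the α‑carbon (C1–C10). The closest known reaction is the metal–salen‑catalysed Diels–Alder reaction of 1‑amino‑3‑siloxybutadienes with α‑substituted acroleins, which builds formyl‑bearing quaternary centres; the β‑substituent here puts 3 at the slow end of that class. Ring A closes as a six‑membered carbocycle by intermolecular suprafacial addition on both partners. C10 and C5 form together: their trans C9/C6 relationship is a direct transcription of the E geometry of 3, their absolute configuration follows from the enal face left open by the chiral ligand, and the C1 configuration (endo or exo) does not matter because that centre is destroyed in step 6. The step needs regio‑, relative and facial selectivity, secured respectively by the matched polarisation of 8 and 3, by the stereospecificity of the cycloaddition and by the catalyst. The silyl enol ether and the carbamate are kept in 9 as a masked C3 ketone and a masked C1–C2 alkene.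

Step 6
Reactants: 9 cycloadduct
Product: 11 (4S,5R)‑5‑[2‑(benzyloxy)ethyl]‑4‑(1‑hydroxypropyl)‑4‑methylcyclohex‑2‑en‑1‑one (carbinol epimers), via carbinol cycloadduct 10 (not isolated)
Conditions: EtMgBr, THF, −78 → −40 °C; NH4Cl (aq); crude 10, HF (48% aq), MeCN, 0 °C → rt
Reagents that add atoms: ethylmagnesium bromide, CC[Mg]Br
Why: Grignard addition meets a single electrophile because the C3 ketone is still a silyl enol ether, and HF then cleaves the enol ether and expels the β‑carbamate (E1cB‑type elimination) to uncover the C1–C2 enone; the carbinol centre is left uncontrolled since it is oxidised in step 10.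

Step 7
Reactants: 11 hydroxy enone
Product: 12 (4S,5R)‑5‑[2‑(benzyloxy)ethyl]‑4‑{1‑[(benzyloxy)methoxy]propyl}‑4‑methylcyclohex‑2‑en‑1‑one (side‑chain epimers)
Conditions: BnOCH2Cl, i‑Pr2NEt, n‑Bu4NI (cat.), CH2Cl2, 40 °C
Reagents that add atoms: benzyl chloromethyl ether, ClCOCc1ccccc1
Why: Acetal‑type O‑alkylation with an α‑chloro ether masks the hindered secondary hydroxyl, which as an alkoxide γ to the enone could fragment by vinylogous retro‑aldol cleavage in step 8, with a group that later leaves by hydrogenolysis together with the benzyl ether.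

Step 8
Reactants: 12 protected enone
Product: 14 (4R,5S)‑5‑[2‑(benzyloxy)ethyl]‑4‑{1‑[(benzyloxy)methoxy]propyl}‑4,6,6‑trimethylcyclohex‑2‑en‑1‑one (side‑chain epimers), via monomethyl enone 13 (not isolated)
Conditions: LiN(i‑Pr)2 (1.1 equiv), THF, −78 °C; MeI, −78 → −20 °C; LiN(i‑Pr)2 (1.3 equiv), −78 °C; MeI, −78 → 0 °C
Reagents that add atoms: iodomethane, CI
Why: Because C10 is quaternary the enone has no γ‑hydrogen, so the amide base can only form the cross‑conjugated C3–C4 enolate, and two successive enolate alkylations should install the C4 gem‑dimethyl group; the transient C4 stereocentre of 13 vanishes in the second alkylation.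

Step 9
Reactants: 14 gem‑dimethyl enone
Product: 15 (3S,4R)‑3‑(2‑hydroxyethyl)‑4‑(1‑hydroxypropyl)‑2,2,4‑trimethylcyclohexan‑1‑one (carbinol epimers)
Conditions: H2 (1 atm), Pd/C (10%), EtOH, rt
Reagents that add atoms: none
Why: Heterogeneous catalytic hydrogenation saturates the C1–C2 alkene and hydrogenolyses both benzylic C–O bonds, the hemiacetal left from the benzyloxymethyl group losing formaldehyde, so both hydroxyls needed for the next step are freed at once.

Step 10
Reactants: 15 keto diol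
Product: 16 2‑[(1R,6R)‑2,2,6‑trimethyl‑3‑oxo‑6‑propanoylcyclohexyl]acetaldehyde
Conditions: (COCl)2, DMSO, CH2Cl2, −78 → −45 °C; Et3N, −78 → 0 °C
Reagents that add atoms: none
Why: Swern oxidation turns both hydroxyls into alkoxysulfonium ions before any carbonyl exists and only then, on adding the amine, into the C7 aldehyde and the C9 ethyl ketone, which avoids a hydroxy aldehyde that would close to a lactol and be over‑oxidised to the lactone; the carbinol epimers converge to one compound.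

Step 11
Reactants: 16 keto aldehyde
Product: 18 (4aR,8aR)‑2,5,5,8a‑tetramethyl‑4a,7,8,8a‑tetrahydronaphthalene‑1,6(4H,5H)‑dione, via ketol 17 (not isolated)
Conditions: KOH (0.2 M), MeOH, 0 °C → rt
Reagents that add atoms: none
Why: Intramolecular aldol condensation can close a fused six‑membered ring only through the C8 enolate of the ethyl ketone attacking the C7 aldehyde, since every other enolate–carbonyl pairing gives a four‑membered ring or a bridged ketol that cannot dehydrate, and loss of water then fixes the C7–C8 alkene; the trans ring fusion is inherited from C5 and C10, neither of which is enolisable.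

Step 12
Reactants: 18 enedione
Product: 19 (4aR,6R,8aR)‑6‑hydroxy‑2,5,5,8a‑tetramethyl‑4a,5,6,7,8,8a‑hexahydronaphthalen‑1(4H)‑one
Conditions: NaBH4, MeOH–CH2Cl2, −40 → −20 °C
Reagents that add atoms: none
Why: Borohydride reduces the saturated C3 ketone in preference to the conjugated, doubly flanked C9 carbonyl (chemoselective hydride reduction), and axial hydride delivery on the face opposite the axial C4 and C10 methyl groups should give the equatorial alcohol.

Step 13
Reactants: 19 hydroxy enone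
Product: 20 (4aR,6R,8aR)‑6‑[(tert‑butyldimethylsilyl)oxy]‑2,5,5,8a‑tetramethyl‑4a,5,6,7,8,8a‑hexahydronaphthalen‑1(4H)‑one
Conditions: TBSOTf, 2,6‑lutidine, CH2Cl2, 0 °C
Reagents that add atoms: tert‑butyldimethylsilyl trifluoromethanesulfonate, CC(C)(C)[Si](C)(C)OS(=O)(=O)C(F)(F)F
Why: Silylation with the silyl triflate and a hindered pyridine base protects the neopentyl‑type alcohol as an ether that withstands the organometallic, oxidative, dissolving‑metal and mildly acidic steps that follow.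

Step 14
Reactants: 20 silyl ether enone; 21 2‑(2‑bromoethyl)‑2‑methyl‑1,3‑dioxolane
Product: 23 (3R,5R,10R)‑3‑[(tert‑butyldimethylsilyl)oxy]‑13,13‑(ethylenedioxy)‑14,15‑dinorlabd‑7‑en‑9‑ol (C9 epimers), via Grignard reagent 22 (not isolated)
Conditions: 21, Mg, THF, 25 °C; CeCl3 (anhydrous), THF, −78 °C; 20, −78 → 0 °C; NH4Cl (aq)
Reagents that add atoms: none
Why: Transmetallation of the Grignard reagent gives a less basic, more oxophilic organocerium species whose 1,2‑addition to the hindered, non‑enolisable C9 carbonyl should outrun conjugate addition, β‑hydride reduction and γ‑deprotonation; the configuration of the new carbinol is irrelevant because C9 becomes sp2 in step 15.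

Step 15
Reactants: 23 tertiary allylic alcohol
Product: 24 (3R,5S,10R)‑3‑[(tert‑butyldimethylsilyl)oxy]‑13,13‑(ethylenedioxy)‑14,15‑dinorlabd‑8‑en‑7‑one
Conditions: (C5H5NH)[CrO3Cl] (pyridinium chlorochromate), 4 Å MS, CH2Cl2, rt
Reagents that add atoms: pyridinium chlorochromate, [O-][Cr](=O)(=O)Cl.c1cc[nH+]cc1
Why: In the Babler–Dauben oxidative transposition the chromate ester of the tertiary allylic alcohol undergoes a [3,3] shift to the secondary C7 position and is oxidised there, which moves the oxygen to C7 and leaves the side chain on the β‑carbon of a C8–C9 enone.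

Step 16
Reactants: 24 enone
Product: 26 (3R,5S,9S,10R)‑3‑[(tert‑butyldimethylsilyl)oxy]‑13,13‑(ethylenedioxy)‑14,15‑dinorlabd‑7‑en‑7‑yl trifluoromethanesulfonate, via lithium enolate 25 (not isolated)
Conditions: Li (2.1 equiv), NH3(l)–THF, t‑BuOH (1 equiv), −78 °C; NH3 off; PhNTf2, THF, 0 °C → rt
Reagents that add atoms: N‑phenylbis(trifluoromethanesulfonimide), O=S(=O)(N(c1ccccc1)S(=O)(=O)C(F)(F)F)C(F)(F)F
Why: Dissolving‑metal (Birch‑type) reduction of the enone protonates the β‑carbon C9 axially, on the face opposite the axial C10 methyl group, so the side chain becomes equatorial as in the target, and the regiodefined C7–C8 lithium enolate is then trapped on oxygen as the enol triflate.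

Step 17
Reactants: 26 enol triflate
Product: 27 (3R,5S,9R,10S)‑3‑[(tert‑butyldimethylsilyl)oxy]‑13,13‑(ethylenedioxy)‑14,15‑dinorlabd‑7‑ene
Conditions: Pd(OAc)2 (5 mol%), PPh3 (10 mol%), Et3N, HCO2H, DMF, 60 °C
Reagents that add atoms: none
Why: Palladium‑catalysed reduction of the enol triflate with formate as hydride source (oxidative addition, decarboxylation, reductive elimination) replaces the triflate by hydrogen without moving the alkene, giving the trisubstituted C7–C8 double bond.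

Step 18
Reactants: 27 ketal
Product: 28 (3R,5S,9R,10S)‑3‑[(tert‑butyldimethylsilyl)oxy]‑14,15‑dinorlabd‑7‑en‑13‑one
Conditions: pyridinium p‑toluenesulfonate, acetone–H2O (9:1), 55 °C
Reagents that add atoms: water, O
Why: Ketal hydrolysis with a weak pyridinium acid frees the C13 methyl ketone, while the hindered secondary silyl ether and the trisubstituted alkene are expected to stay untouched.

Step 19
Reactants: 28 methyl ketone
Product: 29 ethyl (3R,5S,9R,10S,13E)‑3‑[(tert‑butyldimethylsilyl)oxy]labda‑7,13‑dien‑15‑oate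
Conditions: (EtO)2P(O)CH2CO2Et, NaH, THF, 0 → 50 °C
Reagents that add atoms: triethyl phosphonoacetate, CCOC(=O)CP(=O)(OCC)OCC
Why: Horner–Wadsworth–Emmons olefination of the unhindered methyl ketone with the stabilised phosphonate anion favours the (E)‑enoate, and the minor Z isomer is to be removed by chromatography here or after step 20.

Step 20
Reactants: 29 enoate
Product: 30 (3R,5S,9R,10S,13E)‑3‑[(tert‑butyldimethylsilyl)oxy]labda‑7,13‑dien‑15‑ol
Conditions: i‑Bu2AlH, CH2Cl2, −78 °C; KNaC4H4O6 (aq)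
Reagents that add atoms: none
Why: 1,2‑Reduction of the conjugated ester with a dialkylaluminium hydride at low temperature gives the allylic alcohol and leaves the alkenes and the silyl ether alone.

Step 21
Reactants: 31 12‑bromododecan‑1‑ol
Product: 32 [(12‑bromododecyl)oxy](tert‑butyl)dimethylsilane
Conditions: TBSCl, imidazole, DMF, rt
Reagents that add atoms: tert‑butyldimethylsilyl chloride, CC(C)(C)[Si](C)(C)Cl
Why: Standard silylation of a primary alcohol with the silyl chloride and imidazole.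

Step 22
Reactants: 32 bromo silyl ether
Product: 33 tert‑butyldimethyl(tetradec‑13‑yn‑1‑yloxy)silane
Conditions: LiC≡CH·H2NCH2CH2NH2, DMSO, 10 °C → rt
Reagents that add atoms: lithium acetylide–ethylenediamine complex, [Li]C#C.NCCN
Why: SN2 alkylation of lithium acetylide by the primary bromide in a dipolar aprotic solvent extends the chain by a terminal alkyne.

Step 23
Reactants: 33 terminal alkyne; 34 16‑bromohexadecanoic acid
Product: 35 30‑[(tert‑butyldimethylsilyl)oxy]triacont‑17‑ynoic acid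
Conditions: 33, n‑BuLi, THF, −40 → 0 °C; 34 pre‑treated with LiN(SiMe3)2 (1 equiv), THF–DMPU, 0 → 45 °C; citric acid (aq)
Reagents that add atoms: none
Why: SN2 alkylation of the lithium alkynide by the primary bromide of the preformed lithium ω‑bromocarboxylate joins the C14 and C16 pieces into the C30 chain, the acid being protected as its salt.

Step 24
Reactants: 35 alkynoic acid
Product: 36 30‑[(tert‑butyldimethylsilyl)oxy]triacontanoic acid
Conditions: H2 (1 atm), Pd/C (10%), EtOAc–THF, 40 °C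
Reagents that add atoms: none
Why: Catalytic hydrogenation saturates the internal alkyne to the straight chain, with the silyl ether and the carboxylic acid inert.

Step 25
Reactants: 30 allylic alcohol; 36 silyloxy acid
Product: 37 (3R,5S,9R,10S,13E)‑3‑[(tert‑butyldimethylsilyl)oxy]labda‑7,13‑dien‑15‑yl 30‑[(tert‑butyldimethylsilyl)oxy]triacontanoate
Conditions: EDC·HCl, DMAP, CH2Cl2–THF, 30 °C
Reagents that add atoms: none
Why: Carbodiimide/DMAP (Steglich) esterification acylates the primary allylic alcohol under neutral conditions that avoid allylic ionisation, the ω‑hydroxyl of the acid being masked against self‑condensation.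

Step 26
Reactants: 37 bis‑silyl ester
Product: 38 (3R,5S,9R,10S,13E)‑3‑hydroxylabda‑7,13‑dien‑15‑yl 30‑hydroxytriacontanoate
Conditions: HF·pyridine, THF–pyridine, 0 °C → rt
Reagents that add atoms: none
Why: Fluoride‑mediated desilylation under buffered conditions removes the primary and the hindered secondary silyl ether in one operation without cleaving the allylic ester or shifting the alkenes.

**Compound list**

1 | 3‑(benzyloxy)propanal | O=CCCOCc1ccccc1 | starting material
2 | 2‑(triphenylphosphoranylidene)propanal | CC(C=O)=P(c1ccccc1)(c1ccccc1)c1ccccc1 | starting material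
3 | (E)‑5‑(benzyloxy)‑2‑methylpent‑2‑enal | O=C/C(C)=C/CCOCc1ccccc1 | intermediate
4 | (E)‑4‑methoxybut‑3‑en‑2‑one | CO/C=C/C(C)=O | starting material
5 | benzylamine | NCc1ccccc1 | starting material
6 | (Z)‑4‑(benzylamino)but‑3‑en‑2‑one | CC(=O)/C=C\NCc1ccccc1 | intermediate
7 | methyl benzyl[(1E)‑3‑oxobut‑1‑en‑1‑yl]carbamate | COC(=O)N(Cc1ccccc1)/C=C/C(C)=O | intermediate
8 | methyl benzyl{(1E)‑3‑[(tert‑butyldimethylsilyl)oxy]buta‑1,3‑dien‑1‑yl}carbamate | COC(=O)N(Cc1ccccc1)/C=C/C(=C)O[Si](C)(C)C(C)(C)C | intermediate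
9 | methyl benzyl{(5R,6S)‑5‑[2‑(benzyloxy)ethyl]‑3‑[(tert‑butyldimethylsilyl)oxy]‑6‑formyl‑6‑methylcyclohex‑2‑en‑1‑yl}carbamate, C1 epimers | c1ccccc1COCC[C@@H]1CC(O[Si](C)(C)C(C)(C)C)=CC(N(Cc2ccccc2)C(=O)OC)[C@@]1(C)C=O | intermediate
10 | methyl benzyl{(5R,6S)‑5‑[2‑(benzyloxy)ethyl]‑3‑[(tert‑butyldimethylsilyl)oxy]‑6‑(1‑hydroxypropyl)‑6‑methylcyclohex‑2‑en‑1‑yl}carbamate, C1 and carbinol epimers | c1ccccc1COCC[C@@H]1CC(O[Si](C)(C)C(C)(C)C)=CC(N(Cc2ccccc2)C(=O)OC)[C@@]1(C)C(O)CC | intermediate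
11 | (4S,5R)‑5‑[2‑(benzyloxy)ethyl]‑4‑(1‑hydroxypropyl)‑4‑methylcyclohex‑2‑en‑1‑one, carbinol epimers | c1ccccc1COCC[C@@H]1CC(=O)C=C[C@@]1(C)C(O)CC | intermediate
12 | (4S,5R)‑5‑[2‑(benzyloxy)ethyl]‑4‑{1‑[(benzyloxy)methoxy]propyl}‑4‑methylcyclohex‑2‑en‑1‑one, side‑chain epimers | c1ccccc1COCC[C@@H]1CC(=O)C=C[C@@]1(C)C(CC)OCOCc1ccccc1 | intermediate
13 | 5‑[2‑(benzyloxy)ethyl]‑4‑{1‑[(benzyloxy)methoxy]propyl}‑4,6‑dimethylcyclohex‑2‑en‑1‑one, ring centres C4 and C5 as in 12, C6 epimers | c1ccccc1COCC[C@@H]1C(C)C(=O)C=C[C@@]1(C)C(CC)OCOCc1ccccc1 | intermediate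
14 | (4R,5S)‑5‑[2‑(benzyloxy)ethyl]‑4‑{1‑[(benzyloxy)methoxy]propyl}‑4,6,6‑trimethylcyclohex‑2‑en‑1‑one, side‑chain epimers | c1ccccc1COCC[C@@H]1C(C)(C)C(=O)C=C[C@@]1(C)C(CC)OCOCc1ccccc1 | intermediate
15 | (3S,4R)‑3‑(2‑hydroxyethyl)‑4‑(1‑hydroxypropyl)‑2,2,4‑trimethylcyclohexan‑1‑one, carbinol epimers | OCC[C@@H]1C(C)(C)C(=O)CC[C@@]1(C)C(O)CC | intermediate
16 | 2‑[(1R,6R)‑2,2,6‑trimethyl‑3‑oxo‑6‑propanoylcyclohexyl]acetaldehyde | O=CC[C@@H]1C(C)(C)C(=O)CC[C@@]1(C)C(=O)CC | intermediate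
17 | 3‑hydroxy‑2,5,5,8a‑tetramethyloctahydronaphthalene‑1,6(2H,5H)‑dione, ring fusion as in 18, C2 and C3 epimers | CC1C(O)C[C@@H]2C(C)(C)C(=O)CC[C@@]2(C)C1=O | intermediate
18 | (4aR,8aR)‑2,5,5,8a‑tetramethyl‑4a,7,8,8a‑tetrahydronaphthalene‑1,6(4H,5H)‑dione | CC1=CC[C@@H]2C(C)(C)C(=O)CC[C@@]2(C)C1=O | intermediate
19 | (4aR,6R,8aR)‑6‑hydroxy‑2,5,5,8a‑tetramethyl‑4a,5,6,7,8,8a‑hexahydronaphthalen‑1(4H)‑one | CC1=CC[C@@H]2C(C)(C)[C@H](O)CC[C@@]2(C)C1=O | intermediate
20 | (4aR,6R,8aR)‑6‑[(tert‑butyldimethylsilyl)oxy]‑2,5,5,8a‑tetramethyl‑4a,5,6,7,8,8a‑hexahydronaphthalen‑1(4H)‑one | CC1=CC[C@@H]2C(C)(C)[C@H](O[Si](C)(C)C(C)(C)C)CC[C@@]2(C)C1=O | intermediate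
21 | 2‑(2‑bromoethyl)‑2‑methyl‑1,3‑dioxolane | CC1(CCBr)OCCO1 | starting material
22 | [2‑(2‑methyl‑1,3‑dioxolan‑2‑yl)ethyl]magnesium bromide | CC1(CC[Mg]Br)OCCO1 | intermediate
23 | (3R,5R,10R)‑3‑[(tert‑butyldimethylsilyl)oxy]‑13,13‑(ethylenedioxy)‑14,15‑dinorlabd‑7‑en‑9‑ol, C9 epimers (labdane numbering) | CC1=CC[C@@H]2C(C)(C)[C@H](O[Si](C)(C)C(C)(C)C)CC[C@@]2(C)C1(O)CCC3(C)OCCO3 | intermediate
24 | (3R,5S,10R)‑3‑[(tert‑butyldimethylsilyl)oxy]‑13,13‑(ethylenedioxy)‑14,15‑dinorlabd‑8‑en‑7‑one | CC1=C(CCC3(C)OCCO3)[C@]2(C)CC[C@@H](O[Si](C)(C)C(C)(C)C)C(C)(C)[C@H]2CC1=O | intermediate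
25 | lithium C7–C8 enolate of the 9‑H ketone, stereocentres as in 26 | CC1=C(O[Li])C[C@@H]2C(C)(C)[C@H](O[Si](C)(C)C(C)(C)C)CC[C@@]2(C)[C@@H]1CCC3(C)OCCO3 | intermediate
26 | (3R,5S,9S,10R)‑3‑[(tert‑butyldimethylsilyl)oxy]‑13,13‑(ethylenedioxy)‑14,15‑dinorlabd‑7‑en‑7‑yl trifluoromethanesulfonate | CC1=C(OS(=O)(=O)C(F)(F)F)C[C@@H]2C(C)(C)[C@H](O[Si](C)(C)C(C)(C)C)CC[C@@]2(C)[C@@H]1CCC3(C)OCCO3 | intermediate
27 | (3R,5S,9R,10S)‑3‑[(tert‑butyldimethylsilyl)oxy]‑13,13‑(ethylenedioxy)‑14,15‑dinorlabd‑7‑ene | CC1=CC[C@@H]2C(C)(C)[C@H](O[Si](C)(C)C(C)(C)C)CC[C@@]2(C)[C@@H]1CCC3(C)OCCO3 | intermediate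
28 | (3R,5S,9R,10S)‑3‑[(tert‑butyldimethylsilyl)oxy]‑14,15‑dinorlabd‑7‑en‑13‑one | CC1=CC[C@@H]2C(C)(C)[C@H](O[Si](C)(C)C(C)(C)C)CC[C@@]2(C)[C@@H]1CCC(C)=O | intermediate
29 | ethyl (3R,5S,9R,10S,13E)‑3‑[(tert‑butyldimethylsilyl)oxy]labda‑7,13‑dien‑15‑oate | CC1=CC[C@@H]2C(C)(C)[C@H](O[Si](C)(C)C(C)(C)C)CC[C@@]2(C)[C@@H]1CC/C(C)=C/C(=O)OCC | intermediate
30 | (3R,5S,9R,10S,13E)‑3‑[(tert‑butyldimethylsilyl)oxy]labda‑7,13‑dien‑15‑ol | CC1=CC[C@@H]2C(C)(C)[C@H](O[Si](C)(C)C(C)(C)C)CC[C@@]2(C)[C@@H]1CC/C(C)=C/CO | intermediate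
31 | 12‑bromododecan‑1‑ol | OCCCCCCCCCCCCBr | starting material
32 | [(12‑bromododecyl)oxy](tert‑butyl)dimethylsilane | CC(C)(C)[Si](C)(C)OCCCCCCCCCCCCBr | intermediate
33 | tert‑butyldimethyl(tetradec‑13‑yn‑1‑yloxy)silane | CC(C)(C)[Si](C)(C)OCCCCCCCCCCCCC#C | intermediate
34 | 16‑bromohexadecanoic acid | OC(=O)CCCCCCCCCCCCCCCBr | starting material
35 | 30‑[(tert‑butyldimethylsilyl)oxy]triacont‑17‑ynoic acid | OC(=O)CCCCCCCCCCCCCCCC#CCCCCCCCCCCCCO[Si](C)(C)C(C)(C)C | intermediate
36 | 30‑[(tert‑butyldimethylsilyl)oxy]triacontanoic acid | OC(=O)CCCCCCCCCCCCCCCCCCCCCCCCCCCCCO[Si](C)(C)C(C)(C)C | intermediate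
37 | (3R,5S,9R,10S,13E)‑3‑[(tert‑butyldimethylsilyl)oxy]labda‑7,13‑dien‑15‑yl 30‑[(tert‑butyldimethylsilyl)oxy]triacontanoate | CC1=CC[C@@H]2C(C)(C)[C@H](O[Si](C)(C)C(C)(C)C)CC[C@@]2(C)[C@@H]1CC/C(C)=C/COC(=O)CCCCCCCCCCCCCCCCCCCCCCCCCCCCCO[Si](C)(C)C(C)(C)C | intermediate
38 | (3R,5S,9R,10S,13E)‑3‑hydroxylabda‑7,13‑dien‑15‑yl 30‑hydroxytriacontanoate (CNP0303636.1) | CC1=CC[C@@H]2C(C)(C)[C@H](O)CC[C@@]2(C)[C@@H]1CC/C(C)=C/COC(=O)CCCCCCCCCCCCCCCCCCCCCCCCCCCCCO | target

**Step count**

Total: 26 steps. Longest linear sequence: 21 steps (steps 2–4, 5–20, 25, 26).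

**Steps most likely to fail**

Step 5. The β‑substituent may slow the cycloaddition so much that the diene is lost to hydrolysis or oligomerisation before it reacts, or the catalyst may discriminate the enal faces poorly. The fallback replaces catalyst control by an auxiliary‑controlled, uncatalysed cycloaddition with a more electron‑rich diene; it sets out from 4 and 3 and returns at 11. Compound 4 is condensed with (2R,5R)‑2,5‑diphenylpyrrolidine to the vinylogous amide (E)‑4‑[(2R,5R)‑2,5‑diphenylpyrrolidin‑1‑yl]but‑3‑en‑2‑one F1. KN(SiMe3)2 and TBSCl convert it into the chiral diene (2R,5R)‑1‑{(1E)‑3‑[(tert‑butyldimethylsilyl)oxy]buta‑1,3‑dien‑1‑yl}‑2,5‑diphenylpyrrolidine F2. Heating F2 with 3 in toluene should give the amino cycloadduct (1S,6R)‑6‑[2‑(benzyloxy)ethyl]‑4‑[(tert‑butyldimethylsilyl)oxy]‑2‑[(2R,5R)‑2,5‑diphenylpyrrolidin‑1‑yl]‑1‑methylcyclohex‑3‑ene‑1‑carbaldehyde F3. EtMgBr then gives the ethyl carbinol 1‑{(1S,6R)‑6‑[2‑(benzyloxy)ethyl]‑4‑[(tert‑butyldimethylsilyl)oxy]‑2‑[(2R,5R)‑2,5‑diphenylpyrrolidin‑1‑yl]‑1‑methylcyclohex‑3‑en‑1‑yl}propan‑1‑ol F4, and HF in MeCN cleaves the enol ether and expels the recoverable auxiliary to give 11.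

Step 14. Addition to the C9 carbonyl, flanked by the quaternary C10 and the methyl‑bearing C8, may be too slow, with β‑hydride reduction or γ‑deprotonation taking over. The fallback uses a small, linear, non‑reducing sp nucleophile and saturates afterwards; it sets out from 20 and returns at 23. But‑3‑yn‑2‑one is ketalised with ethylene glycol to 2‑ethynyl‑2‑methyl‑1,3‑dioxolane F5. Its lithium alkynide (n‑BuLi, THF, −78 °C) is added to 20 to give the propargylic carbinol (3R,5R,10R)‑3‑[(tert‑butyldimethylsilyl)oxy]‑13,13‑(ethylenedioxy)‑14,15‑dinorlabd‑7‑en‑11‑yn‑9‑ol F6. Hydrogenation over Pd/C in EtOAc should saturate the triple bond and leave the hindered trisubstituted C7–C8 alkene, giving 23.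

Step 15. The hindered tertiary chromate ester may ionise and lose water to dienes, or suffer a 1,2‑methyl shift from C10, instead of undergoing the [3,3] shift. The fallback separates transposition from oxidation; it sets out from 23 and returns at 24. The perrhenate ester catalyst O3ReOSiPh3 (Et2O, 0 °C) isomerises 23 without oxidant, the equilibrium being pulled to the secondary alcohol with the tetrasubstituted alkene, (3R,5S,10R)‑3‑[(tert‑butyldimethylsilyl)oxy]‑13,13‑(ethylenedioxy)‑14,15‑dinorlabd‑8‑en‑7‑ol F7. MnO2 in CH2Cl2 then oxidises this allylic alcohol to 24.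

**Further compounds**

F1 | step 5 | (E)‑4‑[(2R,5R)‑2,5‑diphenylpyrrolidin‑1‑yl]but‑3‑en‑2‑one | CC(=O)/C=C/N1[C@@H](c2ccccc2)CC[C@@H]1c1ccccc1
F2 | step 5 | (2R,5R)‑1‑{(1E)‑3‑[(tert‑butyldimethylsilyl)oxy]buta‑1,3‑dien‑1‑yl}‑2,5‑diphenylpyrrolidine | C=C(O[Si](C)(C)C(C)(C)C)/C=C/N1[C@@H](c2ccccc2)CC[C@@H]1c1ccccc1
F3 | step 5 | (1S,6R)‑6‑[2‑(benzyloxy)ethyl]‑4‑[(tert‑butyldimethylsilyl)oxy]‑2‑[(2R,5R)‑2,5‑diphenylpyrrolidin‑1‑yl]‑1‑methylcyclohex‑3‑ene‑1‑carbaldehyde, C2 epimers | c1ccccc1COCC[C@@H]1CC(O[Si](C)(C)C(C)(C)C)=CC(N2[C@@H](c3ccccc3)CC[C@@H]2c2ccccc2)[C@@]1(C)C=O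
F4 | step 5 | 1‑{(1S,6R)‑6‑[2‑(benzyloxy)ethyl]‑4‑[(tert‑butyldimethylsilyl)oxy]‑2‑[(2R,5R)‑2,5‑diphenylpyrrolidin‑1‑yl]‑1‑methylcyclohex‑3‑en‑1‑yl}propan‑1‑ol, C2 and carbinol epimers | c1ccccc1COCC[C@@H]1CC(O[Si](C)(C)C(C)(C)C)=CC(N2[C@@H](c3ccccc3)CC[C@@H]2c2ccccc2)[C@@]1(C)C(O)CC
F5 | step 14 | 2‑ethynyl‑2‑methyl‑1,3‑dioxolane | C#CC1(C)OCCO1
F6 | step 14 | (3R,5R,10R)‑3‑[(tert‑butyldimethylsilyl)oxy]‑13,13‑(ethylenedioxy)‑14,15‑dinorlabd‑7‑en‑11‑yn‑9‑ol, C9 epimers | CC1=CC[C@@H]2C(C)(C)[C@H](O[Si](C)(C)C(C)(C)C)CC[C@@]2(C)C1(O)C#CC3(C)OCCO3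
F7 | step 15 | (3R,5S,10R)‑3‑[(tert‑butyldimethylsilyl)oxy]‑13,13‑(ethylenedioxy)‑14,15‑dinorlabd‑8‑en‑7‑ol, C7 epimers | CC1=C(CCC3(C)OCCO3)[C@]2(C)CC[C@@H](O[Si](C)(C)C(C)(C)C)C(C)(C)[C@H]2CC1O
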